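Numbering: ring A = C6 (spiro), C7 (=C14H2), C8, C9 (OH), C10 (Br), C11 (CMe2); ring B = C6, C5, C4, C3 (CH3, OH), C2 (Cl), C1.
Retrosynthetic cuts, in order: C3–CH3 and C2–Cl (back to a locally symmetric ring B ketone), C8–C9 of ring A, C10–Br, the two C1 units of an isopropenyl group on C7, and last C6–C11.
Enabling feature: in ring A the unit C14=C7–C8–C9(OH) is a 3-methylenecyclohexanol whose carbinol is flanked by the C10 bromide. This is the retron of a carbonyl-ene closure between a C9/C10 alpha-bromoaldehyde and an isopropenyl group (C7, C8, C14), both hanging on the C6–C11 axis.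
Forward order: ring B is bought as a ketal acid; an Ireland–Claisen rearrangement joins C6 to C11; the acid becomes the isopropenyl group and the vinyl group becomes the aldehyde; ring A closes in the ene step; ring B is then chlorinated and methylated.
Stereochemistry: C10 comes from enamine catalysis, C9 from C10 in the chair ene transition state, C6 from a chiral lithium amide that tells C2 from C4, C2 from C6 (axial C7 shields one face of ring B), and C3 from C2 and the ring B chair.
Key step: step 9

Assumption: the sense of induction of the aminocatalyst (step 8) and of the lithium amide (step 11) is read from their standard models, and both are sold as either enantiomer, so a reversed sense would be met with the antipode; the brominating dienone of step 8 is taken as a purchased reagent (2,6-di-tert-butylphenol and Br2 otherwise give it in one operation).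

Step 1
Reactants: 1 1,4-dioxaspiro[4.5]decane-8-carboxylic acid; 2 prenol (3-methylbut-2-en-1-ol)
Product: 3 3-methylbut-2-en-1-yl 1,4-dioxaspiro[4.5]decane-8-carboxylate
Conditions: N,N'-dicyclohexylcarbodiimide, 4-(dimethylamino)pyridine (cat.), CH2Cl2, 0 °C → 23 °C
Reagents that add atoms: none
Why: Steglich esterification, in which the carbodiimide activates 1 and 4-(dimethylamino)pyridine relays the acyl group to the primary allylic alcohol under neutral conditions that leave the ketal and the trisubstituted alkene alone, with no stereocentre involved.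

Step 2
Reactants: 3 3-methylbut-2-en-1-yl 1,4-dioxaspiro[4.5]decane-8-carboxylate
Product: 6 8-(2-methylbut-3-en-2-yl)-1,4-dioxaspiro[4.5]decane-8-carboxylic acid, via silyl ketene acetal 4 (not isolated), via trimethylsilyl ester 5 (not isolated)
Conditions: LiN(i-Pr)2, THF, −78 °C; Me3SiCl; −78 °C → 65 °C; then H2O
Reagents that add atoms: trimethylsilyl chloride, C[Si](C)(C)Cl (its silicon is found in 4 and 5 only)
Why: Ireland–Claisen rearrangement, in which 3 becomes ketene acetal 4 (no E/Z issue because ring B is symmetric) and the chair [3,3] shift, driven by formation of the C=O bond, is an established way to join two fully substituted carbons, here C6 and C11, while the prenyl group turns into the 1,1-dimethylallyl group; C6 stays non-stereogenic and water cleaves silyl ester 5 without harming the ketal.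

Step 3
Reactants: 6 8-(2-methylbut-3-en-2-yl)-1,4-dioxaspiro[4.5]decane-8-carboxylic acid
Product: 7 1-[8-(2-methylbut-3-en-2-yl)-1,4-dioxaspiro[4.5]decan-8-yl]ethan-1-one
Conditions: MeLi (3 equiv), Et2O, 0 °C → 35 °C; inverse quench into cold H2O
Reagents that add atoms: methyllithium, [Li]C
Why: Methyl ketone synthesis from a carboxylic acid and excess methyllithium, in which the carbonyl group is set free only on the aqueous quench and is flanked by quaternary C6, so a second addition is not expected, and ketal and vinyl group are inert to the reagent.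

Step 4
Reactants: 7 1-[8-(2-methylbut-3-en-2-yl)-1,4-dioxaspiro[4.5]decan-8-yl]ethan-1-one
Product: 8 8-(2-methylbut-3-en-2-yl)-8-(prop-1-en-2-yl)-1,4-dioxaspiro[4.5]decane
Conditions: Ph3PCH3Br, KOt-Bu, toluene, 90 °C
Reagents that add atoms: methyltriphenylphosphonium bromide, C[P+](c1ccccc1)(c1ccccc1)c1ccccc1.[Br-]
Why: Wittig methylenation in the KOt-Bu/hot toluene variant used for hindered, enolisable ketones, where enolisation is reversible and olefination is not, so 7 should drain to the isopropenyl compound.

Step 5
Reactants: 8 8-(2-methylbut-3-en-2-yl)-8-(prop-1-en-2-yl)-1,4-dioxaspiro[4.5]decane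
Product: 10 3-methyl-3-[8-(prop-1-en-2-yl)-1,4-dioxaspiro[4.5]decan-8-yl]butan-1-ol, via trialkylborane 9 (not isolated)
Conditions: disiamylborane (from BH3·THF and 2-methylbut-2-ene), THF, 0 °C; then NaOH, H2O2, 0 °C → 23 °C
Reagents that add atoms: disiamylborane, CC(C)C(C)BC(C)C(C)C (its boron and alkyl groups are found in 9 only); hydrogen peroxide, OO
Why: Hydroboration–oxidation with a bulky dialkylborane, which reacts with monosubstituted alkenes much faster than with 1,1-disubstituted ones; the isopropenyl group is further buried between quaternary C6 and C11 and boron goes to the terminal carbon, so oxidation of 9 should give only the primary C9 alcohol.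

Step 6
Reactants: 10 3-methyl-3-[8-(prop-1-en-2-yl)-1,4-dioxaspiro[4.5]decan-8-yl]butan-1-ol
Product: 11 4-(4-hydroxy-2-methylbutan-2-yl)-4-(prop-1-en-2-yl)cyclohexan-1-one
Conditions: 1 M HCl, THF, 23 °C
Reagents that add atoms: water, O
Why: Acid-catalysed ketal hydrolysis, placed at the alcohol stage on purpose so that no aldehyde is present that could undergo a premature acid-induced Prins or ene closure with the isopropenyl group, which dilute acid at room temperature does not protonate.

Step 7
Reactants: 11 4-(4-hydroxy-2-methylbutan-2-yl)-4-(prop-1-en-2-yl)cyclohexan-1-one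
Product: 12 3-methyl-3-[4-oxo-1-(prop-1-en-2-yl)cyclohexyl]butanal
Conditions: 2,2,6,6-tetramethylpiperidin-1-oxyl (TEMPO, 10 mol %), PhI(OAc)2, CH2Cl2, 23 °C
Reagents that add atoms: none
Why: Oxoammonium (TEMPO) oxidation with PhI(OAc)2 as terminal oxidant stops at the aldehyde in the absence of water and touches neither the alkene nor the ketone.

Step 8
Reactants: 12 3-methyl-3-[4-oxo-1-(prop-1-en-2-yl)cyclohexyl]butanal
Product: 13 (2S)-2-bromo-3-methyl-3-[4-oxo-1-(prop-1-en-2-yl)cyclohexyl]butanal
Conditions: (S)-2-{bis[3,5-bis(trifluoromethyl)phenyl](trimethylsilyloxy)methyl}pyrrolidine (20 mol %), PhCO2H (20 mol %), 4,4-dibromo-2,6-di-tert-butylcyclohexa-2,5-dien-1-one, CH2Cl2/pentane, −40 °C; used without chromatography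
Reagents that add atoms: 4,4-dibromo-2,6-di-tert-butylcyclohexa-2,5-dien-1-one, O=C1C(C(C)(C)C)=CC(Br)(Br)C=C1C(C)(C)C
Why: Enamine-catalysed enantioselective alpha-bromination of an aldehyde, known for aldehydes with a tert-alkyl group on the alpha carbon: the bulky amine condenses with the aldehyde and not with the ketone, its s-trans E-enamine is shielded on one face by the diaryl(silyloxy)methyl group and takes Br+ on the open face to set C10 as S, the enamine is far more nucleophilic than the isopropenyl group, and the tert-alkyl neighbour slows enolisation of the product.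

Step 9
Reactants: 13 (2S)-2-bromo-3-methyl-3-[4-oxo-1-(prop-1-en-2-yl)cyclohexyl]butanal
Product: 15 (3R,4S)-4-bromo-3-hydroxy-5,5-dimethyl-1-methylidenespiro[5.5]undecan-9-one, via aluminium alkoxide 14 (not isolated)
Conditions: Me2AlCl (2.5 equiv, 1 M in hexanes), CH2Cl2, −78 °C → −40 °C; cold 1 M HCl
Reagents that add atoms: dimethylaluminium chloride, C[Al](C)Cl (its aluminium, methyl group and chlorine are found in 14 only)
Why: Me2AlCl binds the aldehyde oxygen of 13 (a first equivalent is parked on the more basic but far less electrophilic ring B ketone), the terminal alkene carbon C8 bonds to C9 while a hydrogen of the C14 methyl group moves to oxygen, and the alcohol complex then loses methane to give alkoxide 14, so no acid remains to pull the new C7=C14 bond into the ring. The closest known reaction is the Me2AlCl-promoted type 2 intramolecular carbonyl-ene cyclisation of 5-methylhex-5-enals to 3-methylenecyclohexanols, and alpha-haloaldehydes are established, particularly reactive enophiles. Ring A closes as a six-membered chair, 6-exo-trig at the carbonyl carbon and endo with respect to the alkene, helped by the gem-dialkyl effect of the two quaternary carbons C6 and C11 in the tether. C9 is the only new stereocentre and is controlled by C10: bromine takes the equatorial site, where C10–Br lies antiperiplanar to the forming C8–C9 bond (polar Felkin–Anh alignment), whereas an axial bromine would be 1,3-diaxial to a ring B methylene group on C6. The six-atom hydrogen-transfer array O–C9–C8–C7–C14–H is fused to the chair along C7–C8–C9 like the second ring of a bicyclo[3.3.1]nonane, which holds oxygen axial, so OH and Br should emerge cis (9R,10S). The step needs aldehyde-over-ketone chemoselectivity, secured by the bromine-enhanced electrophilicity of C9 and by the boat that a transannular attack on C3 would demand; a single direction of hydrogen transfer, secured because quaternary C6 leaves C14 as the only allylic C–H donor; and a closed rather than open transition state, for which the small Lewis acid and the low temperature are chosen, while C6 stays non-stereogenic.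

Step 10
Reactants: 15 (3R,4S)-4-bromo-3-hydroxy-5,5-dimethyl-1-methylidenespiro[5.5]undecan-9-one
Product: 16 (3R,4S)-4-bromo-5,5-dimethyl-1-methylidene-3-(triethylsilyloxy)spiro[5.5]undecan-9-one
Conditions: Et3SiOTf, 2,6-lutidine, CH2Cl2, −78 °C → 0 °C
Reagents that add atoms: triethylsilyl trifluoromethanesulfonate, CC[Si](CC)(CC)OS(=O)(=O)C(F)(F)F
Why: Silylation with a silyl triflate and a hindered pyridine base is fast enough for the axial C9 hydroxyl, which faces the axial C11 methyl group, at a temperature where the ring B ketone is not enolised, and it removes the acidic proton beside C10–Br before strong base is used.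

Step 11
Reactants: 16 (3R,4S)-4-bromo-5,5-dimethyl-1-methylidene-3-(triethylsilyloxy)spiro[5.5]undecan-9-one
Product: 17 (6S,9R,10S)-trimethylsilyl enol ether of 16 with the double bond C2=C3 (ring B = C6–C5H2–C4H2–C3(OSiMe3)=C2H–C1H2, ring A as in 16)
Conditions: (R,R)-bis(1-phenylethyl)amine, n-BuLi, THF; Me3SiCl (in situ quench), then 16, −100 °C → −78 °C; Et3N, aq NaHCO3; used without chromatography
Reagents that add atoms: trimethylsilyl chloride, C[Si](C)(C)Cl
Why: Selective deprotonation of a conformationally anchored 4,4-disubstituted cyclohexanone by a C2-symmetric chiral lithium amide with in situ silylation, a known desymmetrisation: with C11 equatorial and C7 axial on ring B the (R,R)-amide should remove the axial hydrogen of the methylene group that becomes C2, in the sense in which it turns 4-tert-butylcyclohexanone into the (S)-enol silane, which makes C6 stereogenic with S configuration and diverts any minor enantiomer of 16 into a separable diastereomer.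

Step 12
Reactants: 17 (6S,9R,10S)-trimethylsilyl enol ether of 16
Product: 18 (2S,6S,9R,10S)-10-bromo-2-chloro-9-(triethylsilyloxy) ketone (16 with an equatorial chlorine on C2, cis to C11 across ring B)
Conditions: N-chlorosuccinimide, THF, −20 °C → 23 °C; aq NaHCO3
Reagents that add atoms: N-chlorosuccinimide, O=C1CCC(=O)N1Cl
Why: Electrophilic chlorination of an enol silane, in which chlorine enters C2 from the ring B face opposite to axial C7 and its methylene group; the resulting equatorial chloride is also the thermodynamic epimer because an axial chlorine would be 1,3-diaxial to C7, and the enol ether outruns the C7=C14 alkene for Cl+.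

Step 13
Reactants: 18 (2S,6S,9R,10S)-10-bromo-2-chloro-9-(triethylsilyloxy) ketone
Product: 19 (2S,3R,6S,9R,10S)-10-bromo-2-chloro-9-(triethylsilyloxy)chamigr-7(14)-en-3-ol
Conditions: MeMgBr, Et2O, −78 °C; pH 7 buffer at −78 °C
Reagents that add atoms: methylmagnesium bromide, C[Mg]Br
Why: Grignard 1,2-addition to an alpha-chloroketone, in which methyl comes in along the equatorial path on the face anti to the C2 chlorine, as in the known preference of 2-chlorocyclohexanones for the cis chlorohydrin, because oxygen then swings axial and away from the nearly eclipsed C2–Cl dipole; this gives axial OH and equatorial CH3 (3R), the cis O/Cl pair cannot close to an epoxide, and the cold quench forestalls semipinacol ring contraction.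

Step 14
Reactants: 19 (2S,3R,6S,9R,10S)-10-bromo-2-chloro-9-(triethylsilyloxy)chamigr-7(14)-en-3-ol
Product: 20 (2S,3R,6S,9R,10S)-10-bromo-2-chlorochamigr-7(14)-ene-3,9-diol (CNP0121782.1)
Conditions: HF·pyridine, pyridine, THF, 0 °C → 23 °C
Reagents that add atoms: none
Why: Fluoride-driven cleavage of the triethylsilyl ether in a buffered, non-basic medium, which should leave both cis halohydrins, the tertiary alcohol and the exocyclic alkene untouched.

Compound list
1 | 1,4-dioxaspiro[4.5]decane-8-carboxylic acid | O=C(O)C1CCC2(CC1)OCCO2 | starting material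
2 | prenol (3-methylbut-2-en-1-ol) | CC(C)=CCO | starting material
3 | 3-methylbut-2-en-1-yl 1,4-dioxaspiro[4.5]decane-8-carboxylate | CC(C)=CCOC(=O)C1CCC2(CC1)OCCO2 | intermediate
4 | prenyl trimethylsilyl ketene acetal of 3 | CC(C)=CCOC(O[Si](C)(C)C)=C1CCC2(CC1)OCCO2 | intermediate
5 | trimethylsilyl 8-(2-methylbut-3-en-2-yl)-1,4-dioxaspiro[4.5]decane-8-carboxylate | C=CC(C)(C)C1(C(=O)O[Si](C)(C)C)CCC2(CC1)OCCO2 | intermediate
6 | 8-(2-methylbut-3-en-2-yl)-1,4-dioxaspiro[4.5]decane-8-carboxylic acid | C=CC(C)(C)C1(C(=O)O)CCC2(CC1)OCCO2 | intermediate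
7 | 1-[8-(2-methylbut-3-en-2-yl)-1,4-dioxaspiro[4.5]decan-8-yl]ethan-1-one | C=CC(C)(C)C1(C(C)=O)CCC2(CC1)OCCO2 | intermediate
8 | 8-(2-methylbut-3-en-2-yl)-8-(prop-1-en-2-yl)-1,4-dioxaspiro[4.5]decane | C=CC(C)(C)C1(C(C)=C)CCC2(CC1)OCCO2 | intermediate
9 | bis(3-methylbutan-2-yl){3-methyl-3-[8-(prop-1-en-2-yl)-1,4-dioxaspiro[4.5]decan-8-yl]butyl}borane | CC(C)C(C)B(CCC(C)(C)C1(C(C)=C)CCC2(CC1)OCCO2)C(C)C(C)C | intermediate
10 | 3-methyl-3-[8-(prop-1-en-2-yl)-1,4-dioxaspiro[4.5]decan-8-yl]butan-1-ol | OCCC(C)(C)C1(C(C)=C)CCC2(CC1)OCCO2 | intermediate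
11 | 4-(4-hydroxy-2-methylbutan-2-yl)-4-(prop-1-en-2-yl)cyclohexan-1-one | OCCC(C)(C)C1(C(C)=C)CCC(=O)CC1 | intermediate
12 | 3-methyl-3-[4-oxo-1-(prop-1-en-2-yl)cyclohexyl]butanal | O=CCC(C)(C)C1(C(C)=C)CCC(=O)CC1 | intermediate
13 | (2S)-2-bromo-3-methyl-3-[4-oxo-1-(prop-1-en-2-yl)cyclohexyl]butanal | O=C[C@@H](Br)C(C)(C)C1(C(C)=C)CCC(=O)CC1 | intermediate
14 | chloro(methyl)aluminium alkoxide of 15 | C=C1C[C@@H](O[Al](C)Cl)[C@@H](Br)C(C)(C)C12CCC(=O)CC2 | intermediate
15 | (3R,4S)-4-bromo-3-hydroxy-5,5-dimethyl-1-methylidenespiro[5.5]undecan-9-one | C=C1C[C@@H](O)[C@@H](Br)C(C)(C)C12CCC(=O)CC2 | intermediate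
16 | (3R,4S)-4-bromo-5,5-dimethyl-1-methylidene-3-(triethylsilyloxy)spiro[5.5]undecan-9-one | C=C1C[C@@H](O[Si](CC)(CC)CC)[C@@H](Br)C(C)(C)C12CCC(=O)CC2 | intermediate
17 | (6S,9R,10S)-trimethylsilyl enol ether of 16, double bond C2=C3 | C=C1C[C@@H](O[Si](CC)(CC)CC)[C@@H](Br)C(C)(C)[C@]12CCC(O[Si](C)(C)C)=CC2 | intermediate
18 | (2S,6S,9R,10S)-10-bromo-2-chloro-9-(triethylsilyloxy) ketone (C3=O) | C=C1C[C@@H](O[Si](CC)(CC)CC)[C@@H](Br)C(C)(C)[C@]12CCC(=O)[C@@H](Cl)C2 | intermediate
19 | (2S,3R,6S,9R,10S)-10-bromo-2-chloro-9-(triethylsilyloxy)chamigr-7(14)-en-3-ol | C=C1C[C@@H](O[Si](CC)(CC)CC)[C@@H](Br)C(C)(C)[C@]12CC[C@@](C)(O)[C@@H](Cl)C2 | intermediate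
20 | (2S,3R,6S,9R,10S)-10-bromo-2-chlorochamigr-7(14)-ene-3,9-diol (CNP0121782.1) | C=C1C[C@@H](O)[C@@H](Br)C(C)(C)[C@]12CC[C@@](C)(O)[C@@H](Cl)C2 | target

Total step count: 14. Longest linear sequence: 14 steps (from 1).

Steps most likely to fail

First, step 9. The closed, concerted transition state may leak into an open, stepwise one, because the aluminium-bound axial oxygen meets the axial C11 methyl group, and the C9 selectivity would then erode.
- The fallback sets out from 13 and returns at 15; it sets C9 by hydride delivery instead of by the ene geometry.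
- The ene mixture from 13 is separated, and the (3S,4S)-bromohydrin ketone F1 is ketalised at C3 (ethylene glycol, pyridinium p-toluenesulfonate, benzene, water separator) to the hydroxy ketal F2.
- Buffered oxidation with the periodinane DMP (1,1,1-triacetoxy-1,1-dihydro-1,2-benziodoxol-3(1H)-one), NaHCO3, CH2Cl2, 0 °C, should give the alpha-bromoketone ketal F3. It is not chromatographed, so the C7=C14 bond has no occasion to move into conjugation.
- i-Bu2AlH in CH2Cl2 at −78 °C should reach C9 along the equatorial path, since the axial C11 methyl group blocks the axial one, and give the axial alcohol ketal F4.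
- 1 M HCl in THF then frees the ring B ketone and gives 15.

Second, step 8. Enamine turnover may be slow at an aldehyde whose alpha carbon is backed by two contiguous quaternary carbons, and enantiomeric purity may be lost through enolisation of the product while it waits.
- The fallback sets out from 12 and returns at 18; it hands the absolute configuration to the chiral amide of step 11.
- Compound 12 is brominated without stereocontrol (same dienone, racemic 2-[diphenyl(trimethylsilyloxy)methyl]pyrrolidine, higher loading, 0 °C). This gives 13 together with the (2R)-bromoaldehyde F5.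
- Steps 9 and 10 carry the pair on, F5 passing through the enantiomeric aluminium alkoxide F6 to the (3S,4R)-bromohydrin ketone F7 and the (3S,4R)-triethylsilyl ether F8.
- The amide of step 11 reads only the ring B chair, so it should take 16 to 17 and F8 to the (6S,9S,10R)-enol silane F9.
- Chlorination as in step 12 then gives 18 beside the (2S,6S,9S,10R)-chloroketone F10.
- These two differ in how ring A is set against ring B, so they are diastereomers that chromatography should part.
- The price is half of the material, and the enantiomeric purity of 18 then rests on the selectivity of the amide.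

Third, step 11. The reagent-controlled choice between the C2 and C4 methylene groups may be opposed by the substrate, because C14H2 eclipses the C6–C1 bond and leans over the axial hydrogen on C2, so the selectivity of deprotonation may erode.
- The fallback sets out from 16 and returns at 18, skipping 17; it replaces kinetic deprotonation by enamine catalysis.
- Reagents: N-chlorosuccinimide, a C2-symmetric 4,5-diphenylimidazolidine (the enantiomer that turns cyclohexanone into (S)-2-chlorocyclohexanone), 2-nitrobenzoic acid, MeCN, −24 °C.
- The enamines toward C2 and C4 interconvert, so C–Cl bond formation decides the outcome.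
- Axial C7 leaves only one ring B face open at either carbon, and the facial preference of the catalyst matches that face at C2 only, so C2 and C6 are set together.
- This detour makes no compound outside the list (entry F0).

Further compounds
F1 | step 9 | (3S,4S)-4-bromo-3-hydroxy-5,5-dimethyl-1-methylidenespiro[5.5]undecan-9-one (C9 epimer of 15) | C=C1C[C@H](O)[C@@H](Br)C(C)(C)C12CCC(=O)CC2
F2 | step 9 | ethylene ketal (at C3) of F1 | C=C1C[C@H](O)[C@@H](Br)C(C)(C)C12CCC3(CC2)OCCO3
F3 | step 9 | (10S)-10-bromo C9 ketone with C3 ethylene ketal | C=C1CC(=O)[C@@H](Br)C(C)(C)C12CCC3(CC2)OCCO3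
F4 | step 9 | ethylene ketal (at C3) of 15 | C=C1C[C@@H](O)[C@@H](Br)C(C)(C)C12CCC3(CC2)OCCO3
F5 | step 8 | (2R)-2-bromo-3-methyl-3-[4-oxo-1-(prop-1-en-2-yl)cyclohexyl]butanal | O=C[C@H](Br)C(C)(C)C1(C(C)=C)CCC(=O)CC1
F6 | step 8 | chloro(methyl)aluminium alkoxide of F7 (enantiomer of 14) | C=C1C[C@H](O[Al](C)Cl)[C@H](Br)C(C)(C)C12CCC(=O)CC2
F7 | step 8 | (3S,4R)-4-bromo-3-hydroxy-5,5-dimethyl-1-methylidenespiro[5.5]undecan-9-one | C=C1C[C@H](O)[C@H](Br)C(C)(C)C12CCC(=O)CC2
F8 | step 8 | (3S,4R)-4-bromo-5,5-dimethyl-1-methylidene-3-(triethylsilyloxy)spiro[5.5]undecan-9-one | C=C1C[C@H](O[Si](CC)(CC)CC)[C@H](Br)C(C)(C)C12CCC(=O)CC2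
F9 | step 8 | (6S,9S,10R)-trimethylsilyl enol ether of F8, double bond C2=C3 | C=C1C[C@H](O[Si](CC)(CC)CC)[C@H](Br)C(C)(C)[C@]12CCC(O[Si](C)(C)C)=CC2
F10 | step 8 | (2S,6S,9S,10R)-10-bromo-2-chloro-9-(triethylsilyloxy) ketone (C3=O) | C=C1C[C@H](O[Si](CC)(CC)CC)[C@H](Br)C(C)(C)[C@]12CCC(=O)[C@@H](Cl)C2
F0 | step 11 | none | none
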